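## Retrosynthetic overview

- The target is taken back, through dealkylation, desilylation and a Friedel–Crafts butanoylation at C1, to a ring A phenol that still has C1–H and is joined through CH2 to the ring B tri-O-methyl ether.
- The strategy rests on ring A: oxygen on C2, C4 and C6 alternates with carbon substituents on C1 (butanoyl), C3 (CH3) and C5 (CH2 to ring B). C4–C5–C6–C1 map onto a 3-ethoxy-4-(arylmethyl)cyclobutenone and C3–C2 onto 1-(triisopropylsiloxy)propyne.
- The benzannulation forms C3–C4 and C1–C2, then re-forms C4–C5 by 6π electrocyclization.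
- The cyclobutenone comes from [2+2] addition of ethoxyacetylene to the ring B aldoketene. The 3-arylpropanoic acid behind it comes from 2,4,6-trimethoxytoluene by formylation, olefination, hydrogenation, propanoylation and saponification. The siloxyalkyne comes from propyne.
- Ring order: ring B is bought intact. Ring A is the only ring of the target that is built (step 8). The four-membered ring made in step 6 is consumed in step 8.

Key step: step 8

Remark: ring A is numbered C1 (butanoyl), C2 (OH), C3 (CH3), C4 (OH), C5 (CH2 bridge), C6 (OH); ring B is the propanoyl ring. The target has no stereocentre, and the cyclobutenone is made and used as a racemate.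

## Route

Step 1
Reactants: 1 2,4,6-trimethoxytoluene
Product: 3 2,4,6-trimethoxy-3-methylbenzaldehyde, via iminium salt 2 (not isolated)
Conditions: POCl3, DMF, 0 °C → rt; then H2O
Reagents that add atoms: N,N-dimethylformamide, CN(C)C=O; water, O
Why: Vilsmeier–Haack formylation of a trialkoxyarene whose two free positions are equivalent, so the chloroiminium ion should give a single aryl iminium salt that water hydrolyses to the aldehyde.

Step 2
Reactants: 3 2,4,6-trimethoxy-3-methylbenzaldehyde
Product: 4 ethyl (E)-3-(2,4,6-trimethoxy-3-methylphenyl)prop-2-enoate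
Conditions: (EtO)2P(O)CH2CO2Et, NaH, THF, 0 °C → rt
Reagents that add atoms: triethyl phosphonoacetate, CCOC(=O)CP(=O)(OCC)OCC
Why: Horner–Wadsworth–Emmons olefination of a non-enolisable aryl aldehyde with a stabilised phosphonate anion should give the E-cinnamate, whose geometry is removed in the next step.

Step 3
Reactants: 4 ethyl (E)-3-(2,4,6-trimethoxy-3-methylphenyl)prop-2-enoate
Product: 5 ethyl 3-(2,4,6-trimethoxy-3-methylphenyl)propanoate
Conditions: H2 (1 atm), 10% Pd/C, EtOAc, rt
Reagents that add atoms: none
Why: Catalytic hydrogenation should saturate the conjugated alkene and leave the aryl methyl ethers and the ester untouched.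

Step 4
Reactants: 5 ethyl 3-(2,4,6-trimethoxy-3-methylphenyl)propanoate; 6 propanoyl chloride
Product: 7 ethyl 3-(2,4,6-trimethoxy-3-methyl-5-propanoylphenyl)propanoate
Conditions: TiCl4, CH2Cl2, −20 → 0 °C
Reagents that add atoms: none
Why: Friedel–Crafts acylation at the single free position of a ring activated by three methoxy groups and not yet deactivated by a carbonyl group, run cold so that the Lewis acid does not cleave a methyl ether ortho to the new ketone.

Step 5
Reactants: 7 ethyl 3-(2,4,6-trimethoxy-3-methyl-5-propanoylphenyl)propanoate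
Product: 8 3-(2,4,6-trimethoxy-3-methyl-5-propanoylphenyl)propanoic acid
Conditions: LiOH, THF/H2O, rt; then 1 M HCl
Reagents that add atoms: lithium hydroxide, [Li+].[OH-]
Why: Saponification of an unhindered ethyl ester, with the aryl ketone shielded from hydroxide by its two ortho methoxy groups.

Step 6
Reactants: 8 3-(2,4,6-trimethoxy-3-methyl-5-propanoylphenyl)propanoic acid; 9 ethoxyacetylene
Product: 12 3-ethoxy-4-[(2,4,6-trimethoxy-3-methyl-5-propanoylphenyl)methyl]cyclobut-2-en-1-one (racemic), via acid chloride 10 (not isolated), via aldoketene 11 (not isolated)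
Conditions: (COCl)2, cat. DMF, CH2Cl2, 0 °C → rt; evaporate; then 9 (3 equiv), Et3N (slow addition), Et2O, 0 °C → rt
Reagents that add atoms: none
Why: Dehydrochlorination of the acid chloride gives the aldoketene, which should undergo the known regioselective [2+2] cycloaddition with the ynol ether (nucleophilic terminal alkyne carbon to the ketene carbonyl carbon) to give the 3-ethoxy-4-substituted cyclobutenone; its one stereocentre is formed without control and is destroyed in step 8.

Step 7
Reactants: 13 propyne
Product: 16 1-[tri(propan-2-yl)silyloxy]prop-1-yne, via propynyllithium 14 (not isolated), via lithium ynolate 15 (not isolated)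
Conditions: n-BuLi, THF, −78 °C; t-BuOOLi (from t-BuOOH and LiHMDS), −78 → 0 °C; TIPSOTf, −78 °C
Reagents that add atoms: tert-butyl hydroperoxide, CC(C)(C)OO; triisopropylsilyl trifluoromethanesulfonate, CC(C)[Si](OS(=O)(=O)C(F)(F)F)(C(C)C)C(C)C
Why: The lithium acetylide should attack the peroxide oxygen of lithium tert-butyl peroxide with loss of tert-butoxide to give the ynolate, which the bulky silyl triflate silylates on oxygen, a known route to triisopropylsiloxyalkynes.

Step 8
Reactants: 12 3-ethoxy-4-[(2,4,6-trimethoxy-3-methyl-5-propanoylphenyl)methyl]cyclobut-2-en-1-one (racemic); 16 1-[tri(propan-2-yl)silyloxy]prop-1-yne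
Product: 21 1-[3-({6-ethoxy-2-hydroxy-3-methyl-4-[tri(propan-2-yl)silyloxy]phenyl}methyl)-2,4,6-trimethoxy-5-methylphenyl]propan-1-one, via vinylketene 17 (not isolated), via alkenylcyclobutenone 18 (not isolated), via dienylketene 19 (not isolated), via cyclohexadienone 20 (not isolated)
Conditions: 16 (2 equiv), PhMe, 110 → 140 °C, sealed tube
Reagents that add atoms: none
Why: Danheiser benzannulation: thermal 4π electrocyclic opening of 12, with the arylmethyl group turning outward, should give the (Z)-vinylketene 17, whose ketene C=C adds the siloxyalkyne in a [2+2] cycloaddition to give 18; the methyl-bearing alkyne carbon bonds to the ketene carbonyl carbon (bond C3–C4) and the oxygen-bearing alkyne carbon to the former C2 of 12 (bond C1–C2). A second 4π opening of 18 gives dienylketene 19, and ring A closes by thermal disrotatory 6π electrocyclization between the ketene carbon C4 and the terminal alkene carbon C5 (bond C4–C5) to cyclohexadienone 20, which tautomerises irreversibly to the phenol. The closest known reaction type is the benzannulation of cyclobutenones with trialkylsiloxyalkynes to resorcinol derivatives, and here the 3-ethoxy group supplies the third oxygen, which ends on C6. No stereocentre is formed, since those of 12, 18 and 20 are lost on the way to the aromatic ring. The step needs the regiochemistry of the ketene–ynol ether [2+2], fixed by the oxygen polarisation of the alkyne and the electrophilic sp carbon of the ketene, and a dienylketene geometry that can close; reversible opening of 18 should funnel material through the isomer with the alkenyl group cis to the ketene, and the outward-turned arylmethyl group leaves only hydrogen on the inside of the closing terminus. The neutral thermal conditions should leave the ring B ketone, the methyl ethers, the silyl ether and the new diarylmethane untouched, and ring A emerges with its three oxygens differentiated as OH (C4), OSi (C2) and OEt (C6).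

Step 9
Reactants: 21 1-[3-({6-ethoxy-2-hydroxy-3-methyl-4-[tri(propan-2-yl)silyloxy]phenyl}methyl)-2,4,6-trimethoxy-5-methylphenyl]propan-1-one; 22 butanoyl chloride
Product: 23 1-[3-({3-butanoyl-2-ethoxy-6-hydroxy-5-methyl-4-[tri(propan-2-yl)silyloxy]phenyl}methyl)-2,4,6-trimethoxy-5-methylphenyl]propan-1-one
Conditions: TiCl4, CH2Cl2, −78 → −20 °C
Reagents that add atoms: none
Why: Friedel–Crafts acylation at C1, the only unsubstituted aromatic carbon in the molecule, which is para to the titanium phenoxide on C4 and ortho to the C2 and C6 oxygens, so it should be attacked at low temperature before the Lewis acid harms the silyl ether or the diarylmethane, while the C4–OH, flanked by CH3 and CH2, resists O-acylation.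

Step 10
Reactants: 23 1-[3-({3-butanoyl-2-ethoxy-6-hydroxy-5-methyl-4-[tri(propan-2-yl)silyloxy]phenyl}methyl)-2,4,6-trimethoxy-5-methylphenyl]propan-1-one
Product: 24 1-[3-[(3-butanoyl-2-ethoxy-4,6-dihydroxy-5-methylphenyl)methyl]-2,4,6-trimethoxy-5-methylphenyl]propan-1-one
Conditions: TBAF, AcOH, THF, 0 °C
Reagents that add atoms: none
Why: Fluoride-mediated desilylation of an aryl silyl ether made labile by the ortho ketone, buffered with acetic acid so that no free phenoxide is present to start base-induced scission of the methylene bridge.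

Step 11
Reactants: 24 1-[3-[(3-butanoyl-2-ethoxy-4,6-dihydroxy-5-methylphenyl)methyl]-2,4,6-trimethoxy-5-methylphenyl]propan-1-one
Product: 25 1-[3-[(2,4,6-trihydroxy-3-methyl-5-propanoylphenyl)methyl]-2,4,6-trihydroxy-5-methylphenyl]butan-1-one (CNP0208000.0)
Conditions: BBr3 (excess), CH2Cl2, −78 °C → rt; then MeOH, H2O
Reagents that add atoms: none
Why: Lewis-acid dealkylation of aryl alkyl ethers with BBr3, in which the ethoxy group and two methoxy groups are activated by chelation to an ortho ketone and the last methoxy group is twisted out of conjugation by its two ortho substituents, while both rings are deactivated by their acyl groups against ipso protonation at the bridge.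

## Compound list

1 | 2,4,6-trimethoxytoluene | Cc1c(OC)cc(OC)cc1OC | starting material
2 | N-methyl-N-[(2,4,6-trimethoxy-3-methylphenyl)methylidene]methanaminium dichlorophosphate | C[N+](C)=Cc1c(OC)c(C)c(OC)cc1OC.[O-]P(=O)(Cl)Cl | intermediate
3 | 2,4,6-trimethoxy-3-methylbenzaldehyde | O=Cc1c(OC)c(C)c(OC)cc1OC | intermediate
4 | ethyl (E)-3-(2,4,6-trimethoxy-3-methylphenyl)prop-2-enoate | CCOC(=O)/C=C/c1c(OC)c(C)c(OC)cc1OC | intermediate
5 | ethyl 3-(2,4,6-trimethoxy-3-methylphenyl)propanoate | CCOC(=O)CCc1c(OC)c(C)c(OC)cc1OC | intermediate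
6 | propanoyl chloride | CCC(=O)Cl | starting material
7 | ethyl 3-(2,4,6-trimethoxy-3-methyl-5-propanoylphenyl)propanoate | CCOC(=O)CCc1c(OC)c(C)c(OC)c(C(=O)CC)c1OC | intermediate
8 | 3-(2,4,6-trimethoxy-3-methyl-5-propanoylphenyl)propanoic acid | OC(=O)CCc1c(OC)c(C)c(OC)c(C(=O)CC)c1OC | intermediate
9 | ethoxyacetylene | CCOC#C | starting material
10 | 3-(2,4,6-trimethoxy-3-methyl-5-propanoylphenyl)propanoyl chloride | ClC(=O)CCc1c(OC)c(C)c(OC)c(C(=O)CC)c1OC | intermediate
11 | 3-(2,4,6-trimethoxy-3-methyl-5-propanoylphenyl)prop-1-en-1-one (aldoketene) | O=C=CCc1c(OC)c(C)c(OC)c(C(=O)CC)c1OC | intermediate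
12 | 3-ethoxy-4-[(2,4,6-trimethoxy-3-methyl-5-propanoylphenyl)methyl]cyclobut-2-en-1-one (racemic) | O=C1C=C(OCC)C1Cc1c(OC)c(C)c(OC)c(C(=O)CC)c1OC | intermediate
13 | propyne | CC#C | starting material
14 | prop-1-yn-1-yllithium | CC#C[Li] | intermediate
15 | lithium prop-1-yn-1-olate | CC#C[O-].[Li+] | intermediate
16 | 1-[tri(propan-2-yl)silyloxy]prop-1-yne | CC#CO[Si](C(C)C)(C(C)C)C(C)C | intermediate
17 | (3Z)-3-ethoxy-5-(2,4,6-trimethoxy-3-methyl-5-propanoylphenyl)penta-1,3-dien-1-one | O=C=C/C(OCC)=C/Cc1c(OC)c(C)c(OC)c(C(=O)CC)c1OC | intermediate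
18 | 4-[(1Z)-1-ethoxy-3-(2,4,6-trimethoxy-3-methyl-5-propanoylphenyl)prop-1-en-1-yl]-2-methyl-3-[tri(propan-2-yl)silyloxy]cyclobut-2-en-1-one (racemic) | O=C1C(C)=C(O[Si](C(C)C)(C(C)C)C(C)C)C1/C(OCC)=C/Cc1c(OC)c(C)c(OC)c(C(=O)CC)c1OC | intermediate
19 | (3E,5Z)-5-ethoxy-2-methyl-7-(2,4,6-trimethoxy-3-methyl-5-propanoylphenyl)-3-[tri(propan-2-yl)silyloxy]hepta-1,3,5-trien-1-one | O=C=C(C)/C(O[Si](C(C)C)(C(C)C)C(C)C)=C\C(OCC)=C\Cc1c(OC)c(C)c(OC)c(C(=O)CC)c1OC | intermediate
20 | 5-ethoxy-2-methyl-6-[(2,4,6-trimethoxy-3-methyl-5-propanoylphenyl)methyl]-3-[tri(propan-2-yl)silyloxy]cyclohexa-2,4-dien-1-one (racemic) | O=C1C(C)=C(O[Si](C(C)C)(C(C)C)C(C)C)C=C(OCC)C1Cc1c(OC)c(C)c(OC)c(C(=O)CC)c1OC | intermediate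
21 | 1-[3-({6-ethoxy-2-hydroxy-3-methyl-4-[tri(propan-2-yl)silyloxy]phenyl}methyl)-2,4,6-trimethoxy-5-methylphenyl]propan-1-one | Cc1c(O)c(Cc2c(OC)c(C)c(OC)c(C(=O)CC)c2OC)c(OCC)cc1O[Si](C(C)C)(C(C)C)C(C)C | intermediate
22 | butanoyl chloride | CCCC(=O)Cl | starting material
23 | 1-[3-({3-butanoyl-2-ethoxy-6-hydroxy-5-methyl-4-[tri(propan-2-yl)silyloxy]phenyl}methyl)-2,4,6-trimethoxy-5-methylphenyl]propan-1-one | CCCC(=O)c1c(OCC)c(Cc2c(OC)c(C)c(OC)c(C(=O)CC)c2OC)c(O)c(C)c1O[Si](C(C)C)(C(C)C)C(C)C | intermediate
24 | 1-[3-[(3-butanoyl-2-ethoxy-4,6-dihydroxy-5-methylphenyl)methyl]-2,4,6-trimethoxy-5-methylphenyl]propan-1-one | CCCC(=O)c1c(OCC)c(Cc2c(OC)c(C)c(OC)c(C(=O)CC)c2OC)c(O)c(C)c1O | intermediate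
25 | 1-[3-[(2,4,6-trihydroxy-3-methyl-5-propanoylphenyl)methyl]-2,4,6-trihydroxy-5-methylphenyl]butan-1-one | CCCC(=O)c1c(O)c(C)c(O)c(Cc2c(O)c(C)c(O)c(C(=O)CC)c2O)c1O | target

## Step count and risks

Total step count: 11. Longest linear sequence: 10 steps (steps 1–6 and 8–11); step 7 is the one-step side branch.

Steps most likely to fail:

1. Step 8 (benzannulation). A 3-alkoxy-4-alkylcyclobutenone has rarely served as the vinylketene source in this reaction. The vinylogous ester may open slowly, so the electron-rich vinylketene could dimerise or polymerise before the siloxyalkyne intercepts it. At the temperature needed the siloxyalkyne may isomerise to a silylketene, or the cascade may stall at the alkenylcyclobutenone.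
 Fallback: the bridge would be made last by the classical Mannich route, setting out from 1 and coming back at 25.
 - Friedel–Crafts acylation of 1 with 6 (TiCl4, CH2Cl2) should give 1-(2,4,6-trimethoxy-3-methylphenyl)propan-1-one F1.
 - BBr3 should convert it into 1-(2,4,6-trihydroxy-3-methylphenyl)propan-1-one F2.
 - The same two operations with 22 should give 1-(2,4,6-trimethoxy-3-methylphenyl)butan-1-one F3 and then 1-(2,4,6-trihydroxy-3-methylphenyl)butan-1-one F4.
 - Aminomethylation of F2 at its only free ring carbon with dimethylmethylideneammonium iodide should give 1-{3-[(dimethylamino)methyl]-2,4,6-trihydroxy-5-methylphenyl}propan-1-one F5.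
 - On heating in dioxane, F5 should lose dimethylamine to the ortho-quinone methide 3,5-dihydroxy-2-methyl-6-methylidene-4-propanoylcyclohexa-2,4-dien-1-one F6, which F4 should trap at its free ring carbon to give 25.

2. Step 9 (butanoylation at C1). The acyl group may go onto oxygen. The electrophile or a proton may attack ipso at C5 and expel the trimethoxybenzyl-type cation, which cleaves the bridge while ring A is still electron-rich. The silyl group may be lost early and the hindered C1 position may react slowly.
 Fallback: the acyl group would be delivered through an ester and light, without a Lewis acid, setting out from 21 and coming back at 24.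
 - TBAF/AcOH should give 1-[3-[(2-ethoxy-4,6-dihydroxy-5-methylphenyl)methyl]-2,4,6-trimethoxy-5-methylphenyl]propan-1-one F7.
 - One equivalent of 22 (Et3N, CH2Cl2, −20 °C) should esterify the less hindered C2–OH to give 5-ethoxy-3-hydroxy-2-methyl-4-[(2,4,6-trimethoxy-3-methyl-5-propanoylphenyl)methyl]phenyl butanoate F8.
 - Irradiation (254 nm, cyclohexane) should bring about a photo-Fries rearrangement. The acyl radical can recombine only at C1, because the other ortho position (C3) and the para position (C5) are blocked, and this gives 24.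

3. Step 11 (exhaustive dealkylation). HBr formed in the flask may cut the methylene bridge and let the halves recombine to symmetric dimers, or the reaction may stop at partly alkylated material.
 Fallback: the alkyl groups would be exchanged for silyl groups under aprotic conditions, setting out from 24 and coming back at 25.
 - Silylation of the two free phenols with N,O-bis(trimethylsilyl)acetamide, then iodotrimethylsilane (from Me3SiCl and NaI, MeCN, 60 °C), should cleave the ethyl and the three methyl ethers by iodide attack on the silyloxonium ions. This should give the persilyl ether 1-[3-({3-butanoyl-5-methyl-2,4,6-tris[(trimethylsilyl)oxy]phenyl}methyl)-5-methyl-2,4,6-tris[(trimethylsilyl)oxy]phenyl]propan-1-one F9.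
 - Methanol at rt should then strip the silyl groups to give 25.

Further compounds

F1 | step 8 | 1-(2,4,6-trimethoxy-3-methylphenyl)propan-1-one | CCC(=O)c1c(OC)cc(OC)c(C)c1OC
F2 | step 8 | 1-(2,4,6-trihydroxy-3-methylphenyl)propan-1-one | CCC(=O)c1c(O)cc(O)c(C)c1O
F3 | step 8 | 1-(2,4,6-trimethoxy-3-methylphenyl)butan-1-one | CCCC(=O)c1c(OC)cc(OC)c(C)c1OC
F4 | step 8 | 1-(2,4,6-trihydroxy-3-methylphenyl)butan-1-one | CCCC(=O)c1c(O)cc(O)c(C)c1O
F5 | step 8 | 1-{3-[(dimethylamino)methyl]-2,4,6-trihydroxy-5-methylphenyl}propan-1-one | CCC(=O)c1c(O)c(CN(C)C)c(O)c(C)c1O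
F6 | step 8 | 3,5-dihydroxy-2-methyl-6-methylidene-4-propanoylcyclohexa-2,4-dien-1-one | C=C1C(=O)C(C)=C(O)C(C(=O)CC)=C1O
F7 | step 9 | 1-[3-[(2-ethoxy-4,6-dihydroxy-5-methylphenyl)methyl]-2,4,6-trimethoxy-5-methylphenyl]propan-1-one | Cc1c(O)cc(OCC)c(Cc2c(OC)c(C)c(OC)c(C(=O)CC)c2OC)c1O
F8 | step 9 | 5-ethoxy-3-hydroxy-2-methyl-4-[(2,4,6-trimethoxy-3-methyl-5-propanoylphenyl)methyl]phenyl butanoate | CCCC(=O)Oc1cc(OCC)c(Cc2c(OC)c(C)c(OC)c(C(=O)CC)c2OC)c(O)c1C
F9 | step 11 | 1-[3-({3-butanoyl-5-methyl-2,4,6-tris[(trimethylsilyl)oxy]phenyl}methyl)-5-methyl-2,4,6-tris[(trimethylsilyl)oxy]phenyl]propan-1-one | CCCC(=O)c1c(O[Si](C)(C)C)c(C)c(O[Si](C)(C)C)c(Cc2c(O[Si](C)(C)C)c(C)c(O[Si](C)(C)C)c(C(=O)CC)c2O[Si](C)(C)C)c1O[Si](C)(C)C
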